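The data were computed for substances that don't exist, and the scatter is random.

| flask | substrate | partner | initiator | radical scavenger | temperature | remark | time |
|---|---|---|---|---|---|---|---|
| birch | 36 mM | 0.80 equiv | 2.3 mol% | 0.1 mol% | 0 °C | the very flask that is asked about, followed so far |  |
| larch | 36 mM | 0.80 equiv | 2.3 mol% | 0.1 mol% | −15 °C | run made earlier |  |
| flask | 36 mM | 0.800 equiv | 2.3 mol% | 0.1 mol% | 0 °C |  | 40 h |

- birch (time / h: target / %, substrate / %): 3.00: 49.8, 40.3; 8.00: 33.8, 23.2; 15.0: 23.7, 14.2; 25.0: 17.7, 9.0; 30.0: 16.5, 6.9
- larch (time / h: target / %, substrate / %): 6.00: 0, 99.3; 15.0: 1.1, 100.1; 30.0: 40.3, 45.9; 48.0: 26.3, 30.9; 60.0: 21.6, 25.7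

(readings scatter by 0.5 percentage points)

- east: at 40 h add partner, 100% of the amount charged, then wait 12 h
- west: at 40 h take out 90% of the target then present, then wait 12 h
- north-west: at 40 h raise the temperature by 15 K, then wait 12 h
- south-east: change nothing and wait 12 h more

- in percentages every species weighs as the substrate in it: one side product counts as two
- what is taken out of target is counted as made
- reactions considered so far: substrate + initiating radical -> capped initiator + first chain carrier; partner + first chain carrier -> target + second chain carrier; substrate + target -> side product; substrate + second chain carrier -> released group + first chain carrier; second chain carrier + radical scavenger -> ended chains B; 2 second chain carrier -> ended chains A; partner -> decomposed reagent; initiator -> 2 initiating radical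
- additions bring no volume worth counting

* target, in percent of the substrate first charged, at 40 h
* which option adds most target ("none" when 2 percentage points or less is all one gets) (east / west / north-west / south-east / none)
* target present, with what was taken out counted in, in percent of the substrate first charged, after west
* target present, with what was taken out counted in, in percent of the substrate first charged, after north-west

At late times the birch run showed one steady thing: target and substrate both fell, yet target minus substrate read 9.5 percentage points of the charge at 15.0 h and 9.6 points at 30.0 h. I saw why it could stand still. The step substrate + target → side product removes one of each and leaves this gap unchanged, while each turn of the chain spends one partner, turns one substrate into target and raises the gap by two. So I read the flat gap of the birch run as a stopped chain.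

Over the birch readings the gap averaged 0.0958. It begins at minus one, so the chain had made half of one plus the gap. I then wrote the balance of partner, the limiting reagent, and divided that amount by its 0.80 equiv. This gave the capture share, the part of the charged partner that became target before the chain stopped: 0.685. I took the remainder, 0.315, to have gone to decomposed reagent.

The share gave the gap, so up to 40 h in the birch flask I took target as substrate plus gap. But one number was not enough. The larch readings gave a share of 0.595, lower than birch, so it belongs to a temperature, and it carries no clock. For the clock I used ln(target/substrate), which rose by 0.0240 h⁻¹ between those two birch readings. Carried on to 40 h, it gave substrate 0.0470 and target 0.143. That substrate exceeded the margin, so I chose east, expecting fresh partner to convert it.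

The forecast gave 14.6% (13.7% to 15.5%), east, 14.4% after west and 11.1% after north-west, reasoning that “Fresh partner should therefore restart the chain”; its target stood slightly above mine. The flask gave 13.9%, with east best at 5.1 points, 13.7% after west and 11.9% after north-west.

    substrate + initiating radical → capped initiator + first chain carrier (k = 1.04 × 10⁵ M⁻¹ s⁻¹, Ea = 20.0 kJ mol⁻¹)
    partner + first chain carrier → target + second chain carrier (k = 75000 M⁻¹ s⁻¹, Ea = 24.0 kJ mol⁻¹)
    substrate + target → side product (k = 0.122 M⁻¹ min⁻¹, Ea = 56.0 kJ mol⁻¹)
    substrate + second chain carrier → released group + first chain carrier (k = 10800 M⁻¹ s⁻¹, Ea = 24.0 kJ mol⁻¹)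
    second chain carrier + radical scavenger → ended chains B (k = 6.57 × 10⁶ M⁻¹ s⁻¹, Ea = 19.0 kJ mol⁻¹)
    2 second chain carrier → ended chains A (k = 4.00 × 10⁶ M⁻¹ s⁻¹, Ea = 8.00 kJ mol⁻¹)
    partner → decomposed reagent (k = 0.00267 min⁻¹, Ea = 81.0 kJ mol⁻¹)
    initiator → 2 initiating radical (k = 1.76 × 10⁻⁴ min⁻¹, Ea = 95.0 kJ mol⁻¹)
    (constants at 0 °C)

This flask's state at 40.0 h, target 13.9% and substrate 4.1% with partner 0%, reckons to a share of 0.686, beside my 0.685. The neighbouring flask, at 9.0 mM of substrate with the same equivalents and loadings, also held partner 0%. Its share reckons to 0.653, lower than 0.685. That neighbouring flask held target 24.2% and substrate 19.8% at 40.0 h.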